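**Retrosynthetic overview**

1. The six Si–O bonds go last. Glycerol unit G2 (threo) comes from an Evans boron syn-aldol that joins the ring-A aryloxyacetyl imide 27 to aldehyde 34, which already holds G3. G1 and G3 (erythro) come from MgCl2-catalysed anti-aldols of aryloxyacetyl imides with silylated vanillin 19.
2. The furofuran core 12 (ring A as allyl ether, ring B as TIPS ether) is made in one operation from the acyclic epoxy cinnamyl ether 9. Compound 9 comes from epoxy alcohol 5 and cinnamyl bromide 8, both from syringaldehyde and vinylmagnesium bromide.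
3. Enabling feature: in the ring C7–O–C9'–C8'–C8, the unit C8'–C9'–O is a disguised terminal oxirane and C8–C7 a disguised sinapyl alkene. C7 is benzylic to the electron-rich 4-alkoxy-3,5-dimethoxyphenyl ring A, so the radical left there after the first cyclization can be oxidized and captured by the oxygen on C9'.
4. Ring order: all five arene rings are bought (syringaldehyde twice, vanillin twice, 4-hydroxy-3-methoxybenzonitrile). Ring C7'–O–C9–C8–C8' closes first (radical 5-exo); ring C7–O–C9'–C8'–C8 closes second and last, in the same flask.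
5. Stereocontrol: C7' from a Sharpless kinetic resolution relays to C8', C8 and C7; the six side-chain centres come from three auxiliary-controlled aldol reactions.

Key step: step 8

**Remarks**

- Numbering: lignan numbering is used for the core. C7/C8/C9 belong to the half whose aryl group (ring A) ends up carrying G2–G3; C7'/C8'/C9' belong to the half whose aryl group (ring B) carries G1. In each glycerol unit, α is the benzylic carbinol carbon, β the aryloxy-bearing carbon and γ the CH2O carbon. In the target, G1 is (αS,βR), G2 is (αR,βR) and G3 is (αR,βS).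
- Assumption on the chemistry: in the MgCl2-catalysed anti-aldol reactions the aldehyde is taken to add to the magnesium-chelated enolate on the face away from the benzyl group of the oxazolidinone. This is the sense expected for N-acyl oxazolidinones and it decides which auxiliary enantiomer is used in steps 13 and 20.

**Route**

Step 1
Reactants: 1 syringaldehyde
Product: 2 3,5-dimethoxy-4-(triisopropylsilyloxy)benzaldehyde
Conditions: TIPSCl, imidazole, DMF, 23 °C
Reagents that add atoms: triisopropylsilyl chloride CC(C)[Si](Cl)(C(C)C)C(C)C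
Why: Imidazole-promoted silylation of the acidic phenol; the TIPS ether is chosen because it should survive Grignard, alkoxide and titanocene chemistry and can later be removed by fluoride while an allyl ether stays.

Step 2
Reactants: 2 3,5-dimethoxy-4-(triisopropylsilyloxy)benzaldehyde; 3 vinylmagnesium bromide
Product: 4 rac-1-[3,5-dimethoxy-4-(triisopropylsilyloxy)phenyl]prop-2-en-1-ol
Conditions: THF, −78 to 0 °C; aq. NH4Cl
Reagents that add atoms: none
Why: Grignard 1,2-addition to an aryl aldehyde; the carbinol centre is formed racemic on purpose and is resolved in step 3.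

Step 3
Reactants: 4 rac-1-[3,5-dimethoxy-4-(triisopropylsilyloxy)phenyl]prop-2-en-1-ol
Product: 5 (S)-[3,5-dimethoxy-4-(triisopropylsilyloxy)phenyl][(2R)-oxiran-2-yl]methanol
Conditions: Ti(OiPr)4 (15 mol %), L-(+)-diisopropyl tartrate (18 mol %), t-BuOOH (0.45 equiv), 4 Å MS, CH2Cl2, −20 °C
Reagents that add atoms: tert-butyl hydroperoxide CC(C)(C)OO
Why: Sharpless kinetic resolution by asymmetric epoxidation: the titanium–L-(+)-tartrate catalyst should epoxidize (R)-4 much faster than (S)-4 and from the face that gives the erythro product, so stopping below half conversion should leave (S)-4 (removed by chromatography) and deliver 5 with the (S)-carbinol centre that becomes C7' and an (R)-oxirane centre that is erased in step 8.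

Step 4
Reactants: 1 syringaldehyde
Product: 6 4-allyloxy-3,5-dimethoxybenzaldehyde
Conditions: allyl bromide, K2CO3, DMF, 23 °C
Reagents that add atoms: allyl bromide C=CCBr
Why: Williamson ether synthesis on the potassium phenoxide; the allyl ether is orthogonal to the silyl ethers and is removed later with zerovalent palladium.

Step 5
Reactants: 6 4-allyloxy-3,5-dimethoxybenzaldehyde; 3 vinylmagnesium bromide
Product: 7 rac-1-(4-allyloxy-3,5-dimethoxyphenyl)prop-2-en-1-ol
Conditions: THF, −78 to 0 °C; aq. NH4Cl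
Reagents that add atoms: none
Why: Grignard 1,2-addition; the carbinol centre is lost in step 6, so no stereocontrol is needed.

Step 6
Reactants: 7 rac-1-(4-allyloxy-3,5-dimethoxyphenyl)prop-2-en-1-ol
Product: 8 (E)-3-(4-allyloxy-3,5-dimethoxyphenyl)prop-2-enyl bromide
Conditions: PBr3 (0.4 equiv), Et2O, 0 °C
Reagents that add atoms: phosphorus tribromide BrP(Br)Br
Why: Bromination with allylic transposition (SN2'/ion-pair pathway): ionization is assisted by ring A and bromide returns at the terminal carbon because this gives the conjugated (E)-styrene, the thermodynamic isomer; the crude bromide is used at once.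

Step 7
Reactants: 5 (S)-[3,5-dimethoxy-4-(triisopropylsilyloxy)phenyl][(2R)-oxiran-2-yl]methanol; 8 (E)-3-(4-allyloxy-3,5-dimethoxyphenyl)prop-2-enyl bromide
Product: 9 (2R)-2-{(S)-[(E)-3-(4-allyloxy-3,5-dimethoxyphenyl)prop-2-enyloxy][3,5-dimethoxy-4-(triisopropylsilyloxy)phenyl]methyl}oxirane
Conditions: NaH, Bu4NI (cat.), THF, 0 °C
Reagents that add atoms: none
Why: Williamson etherification (SN2) of the sodium alkoxide of 5 with a reactive allylic bromide, run cold with the bromide present from the start so that alkylation outruns Payne rearrangement; no stereocentre is touched.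

Step 8
Reactants: 9 (2R)-2-{(S)-[(E)-3-(4-allyloxy-3,5-dimethoxyphenyl)prop-2-enyloxy][3,5-dimethoxy-4-(triisopropylsilyloxy)phenyl]methyl}oxirane
Product: 12 (1R,3aS,4R,6aS)-1-(4-allyloxy-3,5-dimethoxyphenyl)-4-[3,5-dimethoxy-4-(triisopropylsilyloxy)phenyl]tetrahydro-1H,3H-furo[3,4-c]furan (lignan descriptors 7R,8S,7'R,8'S), via benzyltitanium titanium-alkoxide 10 (not isolated), via benzylic iodide 11 (not isolated)
Conditions: Cp2TiCl2 (2.5 equiv), Zn, THF, 23 °C (green Cp2TiCl solution decanted from Zn and added slowly to 9); then I2 (1.5 equiv), THF, 60 °C; aq. Na2S2O3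
Reagents that add atoms: none
Why: Cp2TiCl (trivalent titanium) opens the oxirane of 9 by single-electron transfer at the more substituted C8'–O bond to give a secondary β-titanoxy radical at C8' (Nugent–RajanBabu epoxide homolysis), which adds 5-exo-trig to C8 of the (E)-styrenyl alkene, closes the first ring (C7'–O–C9–C8–C8') and leaves a radical at C7 that is benzylic to ring A. The closest known reaction type is the titanocene-mediated radical cyclization of epoxy cinnamyl ethers followed by iodine treatment, which has been used to make 2,6-diaryl furofuran lignans. In the chair-like Beckwith–Houk transition state the ring B aryl group on C7' sits pseudo-equatorial, which sets C8' trans to it, and the titanoxymethyl group on the radical carbon and the attacked alkene carbon take the cis arrangement usual for 1-substituted hexenyl radicals, which sets the cis ring fusion at C8/C8'; the oxirane stereocentre is erased, so C7' alone fixes the absolute configuration. The C7 radical is captured by a second Cp2TiCl to give 10, iodine converts the benzyl–titanium bond into the benzylic iodide 11, and the titanium alkoxide on C9' displaces iodide in a 5-exo-tet closure (ionization assisted by the 4-alkoxyaryl ring) that forms the last ring (C7–O–C9'–C8'–C8). C7 is set in this closure: the cis-fused bicycle holds O9' and C7 on one face and the aryl group should take the less hindered exo (convex) position, which is also the thermodynamically preferred one for a benzylic centre that can ionize reversibly. The step needs cyclization of the C8' radical to outrun its reduction by a second titanium centre (which would end in β-elimination to an alkene), which the activated styrene acceptor and slow addition of Cp2TiCl should secure, and it needs the aryl allyl and aryl silyl ethers to stay inert toward Cp2TiCl and I2.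

Step 9
Reactants: 12 furofuran core with ring A allyl ether and ring B TIPS ether
Product: 13 4-[(1R,3aS,4R,6aS)-4-(4-allyloxy-3,5-dimethoxyphenyl)tetrahydro-1H,3H-furo[3,4-c]furan-1-yl]-2,6-dimethoxyphenol (ring B phenol)
Conditions: Bu4NF, THF, 0 °C; aq. NH4Cl
Reagents that add atoms: none
Why: Fluoride cleaves the aryl silyl ether (strong Si–F bond, phenoxide leaving group) and should leave the allyl aryl ether and the benzylic ring ethers alone.

Step 10
Reactants: 14 (R)-4-benzyl-2-oxazolidinone; 15 bromoacetyl bromide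
Product: 16 (R)-4-benzyl-3-(bromoacetyl)oxazolidin-2-one
Conditions: n-BuLi, THF, −78 °C; then 15
Reagents that add atoms: none
Why: N-acylation of the lithiated Evans oxazolidinone; at −78 °C the acyl bromide reacts far faster than the alkyl bromide and the auxiliary centre is not involved.

Step 11
Reactants: 13 ring B phenol; 16 (R)-4-benzyl-3-(bromoacetyl)oxazolidin-2-one
Product: 17 (R)-4-benzyl-3-[(aryloxy)acetyl]oxazolidin-2-one in which aryl is ring B of the core (ring A still allyl ether)
Conditions: K2CO3, acetone, 23 °C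
Reagents that add atoms: none
Why: Williamson-type SN2 displacement of the activated α-bromo imide by the potassium phenoxide of ring B; the mild carbonate base should spare the imide and no stereocentre is touched.

Step 12
Reactants: 18 vanillin
Product: 19 3-methoxy-4-(triisopropylsilyloxy)benzaldehyde
Conditions: TIPSCl, imidazole, DMF, 23 °C
Reagents that add atoms: triisopropylsilyl chloride CC(C)[Si](Cl)(C(C)C)C(C)C
Why: Imidazole-promoted silylation of the phenol; the aryl TIPS ether should survive carbonate, boron and hydride steps and falls with fluoride at the end.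

Step 13
Reactants: 17 ring B aryloxyacetyl imide; 19 3-methoxy-4-(triisopropylsilyloxy)benzaldehyde
Product: 21 anti-aldol adduct (R)-4-benzyl-3-{(2S,3S)-2-(ring B aryloxy)-3-hydroxy-3-[3-methoxy-4-(triisopropylsilyloxy)phenyl]propanoyl}oxazolidin-2-one, via O-trimethylsilyl aldol ether 20 (not isolated)
Conditions: MgCl2 (20 mol %), Et3N, Me3SiCl, EtOAc, 23 °C; then citric acid, MeOH
Reagents that add atoms: none
Why: Evans MgCl2-catalysed anti-aldol reaction: soft enolization gives the magnesium-chelated Z-enolate, which the aldehyde should attack on the face away from the benzyl group of the (R)-auxiliary through a boat-like transition state, setting both new centres (anti, 2S,3S in the adduct, that is αS and βR of G1), while silylation of the aldolate turns the catalyst over and the labile silyl ether 20 is cleaved by mild acid.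

Step 14
Reactants: 21 anti-aldol adduct of G1
Product: 22 core carrying on ring B the (αS,βR)-erythro glycerol unit G1 as free α,γ-diol with 4-O-TIPS guaiacyl ring (ring A still allyl ether)
Conditions: LiBH4, MeOH (1 equiv), THF, 0 °C
Reagents that add atoms: none
Why: Reductive removal of the Evans auxiliary with LiBH4 gives the primary alcohol without touching either new stereocentre, the allyl ether or the aryl silyl ether, and returns the auxiliary.

Step 15
Reactants: 22 G1 diol
Product: 23 G1 α,γ-bis(tert-butyldimethylsilyl) ether (ring A allyl ether)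
Conditions: TBSOTf, 2,6-lutidine, CH2Cl2, −78 to 0 °C
Reagents that add atoms: tert-butyldimethylsilyl triflate CC(C)(C)[Si](C)(C)OS(=O)(=O)C(F)(F)F
Why: Silylation of both hydroxyls with the silyl triflate and a hindered base masks them for the boron aldol of step 24, and the groups fall with fluoride at the end.

Step 16
Reactants: 23 G1 bis-silyl ether with ring A allyl ether
Product: 24 ring A phenol (G1 fully silylated on ring B)
Conditions: Pd(PPh3)4 (5 mol %), morpholine, THF, 23 °C
Reagents that add atoms: none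
Why: Tsuji–Trost-type deallylation: zerovalent palladium ionizes the aryl allyl ether to a π-allyl complex that is captured by morpholine, conditions that should leave silyl ethers, benzylic ethers and all stereocentres alone.

Step 17
Reactants: 25 (S)-4-benzyl-2-oxazolidinone; 15 bromoacetyl bromide
Product: 26 (S)-4-benzyl-3-(bromoacetyl)oxazolidin-2-one
Conditions: n-BuLi, THF, −78 °C; then 15
Reagents that add atoms: none
Why: N-acylation of the lithiated Evans oxazolidinone, as in step 10.

Step 18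
Reactants: 24 ring A phenol; 26 (S)-4-benzyl-3-(bromoacetyl)oxazolidin-2-one
Product: 27 (S)-4-benzyl-3-[(aryloxy)acetyl]oxazolidin-2-one in which aryl is ring A of the core (G1 silylated on ring B)
Conditions: K2CO3, acetone, 23 °C
Reagents that add atoms: none
Why: Williamson-type SN2 displacement of the α-bromo imide by the ring A phenoxide, as in step 11; the aryl TIPS and alkyl TBS ethers should tolerate anhydrous carbonate.

Step 19
Reactants: 28 4-hydroxy-3-methoxybenzonitrile; 26 (S)-4-benzyl-3-(bromoacetyl)oxazolidin-2-one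
Product: 29 (S)-4-benzyl-3-[(4-cyano-2-methoxyphenoxy)acetyl]oxazolidin-2-one
Conditions: K2CO3, acetone, 23 °C
Reagents that add atoms: none
Why: Williamson-type SN2 displacement by an unhindered, acidic phenol; the nitrile is a masked aldehyde that cannot act as an aldol acceptor in step 20.

Step 20
Reactants: 29 (S)-4-benzyl-3-[(4-cyano-2-methoxyphenoxy)acetyl]oxazolidin-2-one; 19 3-methoxy-4-(triisopropylsilyloxy)benzaldehyde
Product: 31 anti-aldol adduct (S)-4-benzyl-3-{(2R,3R)-2-(4-cyano-2-methoxyphenoxy)-3-hydroxy-3-[3-methoxy-4-(triisopropylsilyloxy)phenyl]propanoyl}oxazolidin-2-one, via O-trimethylsilyl aldol ether 30 (not isolated)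
Conditions: MgCl2 (20 mol %), Et3N, Me3SiCl, EtOAc, 23 °C; then citric acid, MeOH
Reagents that add atoms: none
Why: Evans MgCl2-catalysed anti-aldol reaction as in step 13, now with the (S)-auxiliary, so that attack on the chelated Z-enolate away from the benzyl group should give the mirror-image anti array (2R,3R in the adduct, that is αR and βS of G3).

Step 21
Reactants: 31 anti-aldol adduct of G3
Product: 32 4-{(1R,2S)-1,3-dihydroxy-1-[3-methoxy-4-(triisopropylsilyloxy)phenyl]propan-2-yloxy}-3-methoxybenzonitrile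
Conditions: LiBH4, MeOH (1 equiv), THF, 0 °C
Reagents that add atoms: none
Why: LiBH4 reduces the imide to the primary alcohol and releases the auxiliary, while the aryl nitrile is not reduced under these conditions and the stereocentres are untouched.

Step 22
Reactants: 32 G3 diol nitrile
Product: 33 α,γ-bis(tert-butyldimethylsilyl) ether of 32
Conditions: TBSOTf, 2,6-lutidine, CH2Cl2, −78 to 0 °C
Reagents that add atoms: tert-butyldimethylsilyl triflate CC(C)(C)[Si](C)(C)OS(=O)(=O)C(F)(F)F
Why: Silylation of both hydroxyls protects them against i-Bu2AlH and Bu2BOTf in the next two steps.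

Step 23
Reactants: 33 G3 bis-silyl ether nitrile
Product: 34 4-{(1R,2S)-1,3-bis(tert-butyldimethylsilyloxy)-1-[3-methoxy-4-(triisopropylsilyloxy)phenyl]propan-2-yloxy}-3-methoxybenzaldehyde
Conditions: i-Bu2AlH, toluene, −78 °C; then aq. potassium sodium tartrate
Reagents that add atoms: water O
Why: i-Bu2AlH adds one hydride to the aryl nitrile to give an N-aluminio aldimine that is stable at −78 °C and is hydrolysed to the aldehyde on work-up; silyl ethers and the aryl ether should survive.

Step 24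
Reactants: 27 ring A aryloxyacetyl imide; 34 aldehyde carrying G3
Product: 35 syn-aldol adduct (S)-4-benzyl-3-[(2S,3R)-2-(ring A aryloxy)-3-hydroxy-3-aryl-propanoyl]oxazolidin-2-one in which the 3-aryl group is the guaiacyl ring of 34
Conditions: Bu2BOTf, Et3N, CH2Cl2, −78 to 0 °C; then 34, −78 to 0 °C; H2O2, MeOH, pH 7 buffer (KH2PO4/K2HPO4), 0 °C
Reagents that add atoms: none
Why: Evans boron syn-glycolate aldol: Bu2BOTf/Et3N gives the Z-boron enolate, which reacts through a Zimmerman–Traxler chair with the auxiliary carbonyl turned away (dipole-minimized), so the (S)-benzyl group should direct formation of the (2S,3R) syn adduct, that is αR and βR (threo) of G2, and the two large fragments are joined in this step.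

Step 25
Reactants: 35 syn-aldol adduct
Product: 36 hexasilyl ether of the target (G2 free α,γ-diol; G1 and G3 each as aryl TIPS ether and α,γ-bis-TBS ether)
Conditions: LiBH4, MeOH (1 equiv), THF, 0 °C
Reagents that add atoms: none
Why: Reductive removal of the Evans auxiliary with LiBH4 gives the G2 primary alcohol without epimerization and leaves all silyl ethers in place.

Step 26
Reactants: 36 hexasilyl ether of the target
Product: 37 CNP0316493.1 (target)
Conditions: Bu4NF, AcOH, THF, 0 to 23 °C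
Reagents that add atoms: none
Why: Global fluoride desilylation of the two aryl TIPS ethers and four alkyl TBS ethers; acetic acid buffers the phenoxides so that the p-hydroxybenzylic alcohols and the furofuran are not exposed to strong base, and no stereocentre is touched.

**Compound list**

1 | syringaldehyde (4-hydroxy-3,5-dimethoxybenzaldehyde) | COc1cc(C=O)cc(OC)c1O | starting material
2 | 3,5-dimethoxy-4-(triisopropylsilyloxy)benzaldehyde | COc1cc(C=O)cc(OC)c1O[Si](C(C)C)(C(C)C)C(C)C | intermediate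
3 | vinylmagnesium bromide | C=C[Mg]Br | starting material
4 | rac-1-[3,5-dimethoxy-4-(triisopropylsilyloxy)phenyl]prop-2-en-1-ol | C=CC(O)c1cc(OC)c(O[Si](C(C)C)(C(C)C)C(C)C)c(OC)c1 | intermediate
5 | (S)-[3,5-dimethoxy-4-(triisopropylsilyloxy)phenyl][(2R)-oxiran-2-yl]methanol | O[C@@H](c1cc(OC)c(O[Si](C(C)C)(C(C)C)C(C)C)c(OC)c1)[C@H]1CO1 | intermediate
6 | 4-allyloxy-3,5-dimethoxybenzaldehyde | C=CCOc1c(OC)cc(C=O)cc1OC | intermediate
7 | rac-1-(4-allyloxy-3,5-dimethoxyphenyl)prop-2-en-1-ol | C=CCOc1c(OC)cc(cc1OC)C(O)C=C | intermediate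
8 | (E)-3-(4-allyloxy-3,5-dimethoxyphenyl)prop-2-enyl bromide | C=CCOc1c(OC)cc(/C=C/CBr)cc1OC | intermediate
9 | (2R)-2-{(S)-[(E)-3-(4-allyloxy-3,5-dimethoxyphenyl)prop-2-enyloxy][3,5-dimethoxy-4-(triisopropylsilyloxy)phenyl]methyl}oxirane | C=CCOc1c(OC)cc(/C=C/CO[C@@H](c2cc(OC)c(O[Si](C(C)C)(C(C)C)C(C)C)c(OC)c2)[C@H]2CO2)cc1OC | intermediate
10 | monocyclic (7'R,8S,8'S)-tetrahydrofuran with C7–TiCp2Cl (ring A benzylic, C7 unassigned) and C9'–O–TiCp2Cl | C=CCOc1c(OC)cc(cc1OC)C([Ti](Cl)(C1C=CC=C1)C1C=CC=C1)[C@@H]1CO[C@@H](c2cc(OC)c(O[Si](C(C)C)(C(C)C)C(C)C)c(OC)c2)[C@@H]1CO[Ti](Cl)(C1C=CC=C1)C1C=CC=C1 | intermediate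
11 | monocyclic (7'R,8S,8'S)-tetrahydrofuran with C7–I (C7 unassigned) and C9'–O–TiCp2Cl | C=CCOc1c(OC)cc(cc1OC)C(I)[C@@H]1CO[C@@H](c2cc(OC)c(O[Si](C(C)C)(C(C)C)C(C)C)c(OC)c2)[C@@H]1CO[Ti](Cl)(C1C=CC=C1)C1C=CC=C1 | intermediate
12 | (1R,3aS,4R,6aS)-1-(4-allyloxy-3,5-dimethoxyphenyl)-4-[3,5-dimethoxy-4-(triisopropylsilyloxy)phenyl]tetrahydro-1H,3H-furo[3,4-c]furan | C=CCOc1c(OC)cc(cc1OC)[C@@H]1OC[C@@H]2[C@H]1CO[C@H]2c1cc(OC)c(O[Si](C(C)C)(C(C)C)C(C)C)c(OC)c1 | intermediate
13 | 4-[(1R,3aS,4R,6aS)-4-(4-allyloxy-3,5-dimethoxyphenyl)tetrahydro-1H,3H-furo[3,4-c]furan-1-yl]-2,6-dimethoxyphenol (ring B phenol) | C=CCOc1c(OC)cc(cc1OC)[C@@H]1OC[C@@H]2[C@H]1CO[C@H]2c1cc(OC)c(O)c(OC)c1 | intermediate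
14 | (R)-4-benzyl-2-oxazolidinone | O=C1N[C@H](Cc2ccccc2)CO1 | starting material
15 | bromoacetyl bromide | BrCC(Br)=O | starting material
16 | (R)-4-benzyl-3-(bromoacetyl)oxazolidin-2-one | O=C(CBr)N1[C@H](Cc2ccccc2)COC1=O | intermediate
17 | ring B aryloxyacetyl imide of the (R)-auxiliary (ring A allyl ether) | C=CCOc1c(OC)cc(cc1OC)[C@@H]1OC[C@@H]2[C@H]1CO[C@H]2c1cc(OC)c(OCC(=O)N2[C@H](Cc3ccccc3)COC2=O)c(OC)c1 | intermediate
18 | vanillin | COc1cc(C=O)ccc1O | starting material
19 | 3-methoxy-4-(triisopropylsilyloxy)benzaldehyde | COc1cc(C=O)ccc1O[Si](C(C)C)(C(C)C)C(C)C | intermediate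
20 | O-trimethylsilyl ether of anti-aldol adduct 21 | C=CCOc1c(OC)cc(cc1OC)[C@@H]1OC[C@@H]2[C@H]1CO[C@H]2c1cc(OC)c(O[C@H](C(=O)N2[C@H](Cc3ccccc3)COC2=O)[C@@H](O[Si](C)(C)C)c2ccc(O[Si](C(C)C)(C(C)C)C(C)C)c(OC)c2)c(OC)c1 | intermediate
21 | (2S,3S) anti-aldol adduct of G1 on ring B with (R)-auxiliary | C=CCOc1c(OC)cc(cc1OC)[C@@H]1OC[C@@H]2[C@H]1CO[C@H]2c1cc(OC)c(O[C@H](C(=O)N2[C@H](Cc3ccccc3)COC2=O)[C@@H](O)c2ccc(O[Si](C(C)C)(C(C)C)C(C)C)c(OC)c2)c(OC)c1 | intermediate
22 | core with (αS,βR)-G1 diol on ring B (aryl TIPS ether; ring A allyl ether) | C=CCOc1c(OC)cc(cc1OC)[C@@H]1OC[C@@H]2[C@H]1CO[C@H]2c1cc(OC)c(O[C@H](CO)[C@@H](O)c2ccc(O[Si](C(C)C)(C(C)C)C(C)C)c(OC)c2)c(OC)c1 | intermediate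
23 | G1 α,γ-bis-TBS ether (ring A allyl ether) | C=CCOc1c(OC)cc(cc1OC)[C@@H]1OC[C@@H]2[C@H]1CO[C@H]2c1cc(OC)c(O[C@H](CO[Si](C)(C)C(C)(C)C)[C@@H](O[Si](C)(C)C(C)(C)C)c2ccc(O[Si](C(C)C)(C(C)C)C(C)C)c(OC)c2)c(OC)c1 | intermediate
24 | ring A phenol with silylated G1 on ring B | Oc1c(OC)cc(cc1OC)[C@@H]1OC[C@@H]2[C@H]1CO[C@H]2c1cc(OC)c(O[C@H](CO[Si](C)(C)C(C)(C)C)[C@@H](O[Si](C)(C)C(C)(C)C)c2ccc(O[Si](C(C)C)(C(C)C)C(C)C)c(OC)c2)c(OC)c1 | intermediate
25 | (S)-4-benzyl-2-oxazolidinone | O=C1N[C@@H](Cc2ccccc2)CO1 | starting material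
26 | (S)-4-benzyl-3-(bromoacetyl)oxazolidin-2-one | O=C(CBr)N1[C@@H](Cc2ccccc2)COC1=O | intermediate
27 | ring A aryloxyacetyl imide of the (S)-auxiliary (silylated G1 on ring B) | O=C(COc1c(OC)cc(cc1OC)[C@@H]1OC[C@@H]2[C@H]1CO[C@H]2c1cc(OC)c(O[C@H](CO[Si](C)(C)C(C)(C)C)[C@@H](O[Si](C)(C)C(C)(C)C)c2ccc(O[Si](C(C)C)(C(C)C)C(C)C)c(OC)c2)c(OC)c1)N1[C@@H](Cc2ccccc2)COC1=O | intermediate
28 | 4-hydroxy-3-methoxybenzonitrile | COc1cc(C#N)ccc1O | starting material
29 | (S)-4-benzyl-3-[(4-cyano-2-methoxyphenoxy)acetyl]oxazolidin-2-one | N#Cc1ccc(OCC(=O)N2[C@@H](Cc3ccccc3)COC2=O)c(OC)c1 | intermediate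
30 | O-trimethylsilyl ether of anti-aldol adduct 31 | COc1cc(ccc1O[Si](C(C)C)(C(C)C)C(C)C)[C@@H](O[Si](C)(C)C)[C@H](C(=O)N1[C@@H](Cc2ccccc2)COC1=O)Oc1ccc(C#N)cc1OC | intermediate
31 | (2R,3R) anti-aldol adduct of G3 with (S)-auxiliary | COc1cc(ccc1O[Si](C(C)C)(C(C)C)C(C)C)[C@@H](O)[C@H](C(=O)N1[C@@H](Cc2ccccc2)COC1=O)Oc1ccc(C#N)cc1OC | intermediate
32 | 4-{(1R,2S)-1,3-dihydroxy-1-[3-methoxy-4-(triisopropylsilyloxy)phenyl]propan-2-yloxy}-3-methoxybenzonitrile | COc1cc(ccc1O[Si](C(C)C)(C(C)C)C(C)C)[C@@H](O)[C@H](CO)Oc1ccc(C#N)cc1OC | intermediate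
33 | α,γ-bis-TBS ether of 32 | COc1cc(ccc1O[Si](C(C)C)(C(C)C)C(C)C)[C@@H](O[Si](C)(C)C(C)(C)C)[C@H](CO[Si](C)(C)C(C)(C)C)Oc1ccc(C#N)cc1OC | intermediate
34 | 4-{(1R,2S)-1,3-bis(tert-butyldimethylsilyloxy)-1-[3-methoxy-4-(triisopropylsilyloxy)phenyl]propan-2-yloxy}-3-methoxybenzaldehyde | COc1cc(ccc1O[Si](C(C)C)(C(C)C)C(C)C)[C@@H](O[Si](C)(C)C(C)(C)C)[C@H](CO[Si](C)(C)C(C)(C)C)Oc1ccc(C=O)cc1OC | intermediate
35 | (2S,3R) syn-aldol adduct joining 27 and 34 ((S)-auxiliary still attached) | COc1cc(ccc1O[Si](C(C)C)(C(C)C)C(C)C)[C@@H](O[Si](C)(C)C(C)(C)C)[C@H](CO[Si](C)(C)C(C)(C)C)Oc1ccc(cc1OC)[C@@H](O)[C@@H](C(=O)N1[C@@H](Cc2ccccc2)COC1=O)Oc1c(OC)cc(cc1OC)[C@@H]1OC[C@@H]2[C@H]1CO[C@H]2c1cc(OC)c(O[C@H](CO[Si](C)(C)C(C)(C)C)[C@@H](O[Si](C)(C)C(C)(C)C)c2ccc(O[Si](C(C)C)(C(C)C)C(C)C)c(OC)c2)c(OC)c1 | intermediate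
36 | hexasilyl ether of the target (G2 free diol) | COc1cc(ccc1O[Si](C(C)C)(C(C)C)C(C)C)[C@@H](O[Si](C)(C)C(C)(C)C)[C@H](CO[Si](C)(C)C(C)(C)C)Oc1ccc(cc1OC)[C@@H](O)[C@@H](CO)Oc1c(OC)cc(cc1OC)[C@@H]1OC[C@@H]2[C@H]1CO[C@H]2c1cc(OC)c(O[C@H](CO[Si](C)(C)C(C)(C)C)[C@@H](O[Si](C)(C)C(C)(C)C)c2ccc(O[Si](C(C)C)(C(C)C)C(C)C)c(OC)c2)c(OC)c1 | intermediate
37 | CNP0316493.1 | COc1cc([C@@H](O)[C@H](CO)Oc2ccc([C@@H](O)[C@@H](CO)Oc3c(OC)cc([C@@H]4OC[C@@H]5[C@H]4CO[C@H]5c4cc(OC)c(O[C@H](CO)[C@@H](O)c5ccc(O)c(OC)c5)c(OC)c4)cc3OC)cc2OC)ccc1O | target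

**Step count and risks**

Total step count: 26.
Longest linear sequence: 15 steps (1, 2, 3, 7, 8, 9, 11, 13, 14, 15, 16, 18, 24, 25, 26), from syringaldehyde.

Steps most likely to fail:

1. Step 8. The process at risk is the oxidative C7–O closure: the benzylic titanium or radical centre may be protonated or may abstract hydrogen before iodination, so that the second ring stays open. The fallback sets out from 9 and comes back at 12. The titanocene cyclization of 9 is run alone and quenched with dilute acid, which should give the monocyclic tetrahydrofuran alcohol with a 4-allyloxy-3,5-dimethoxybenzyl group on C8, F1. Its allyl group is removed with Pd(PPh3)4 and morpholine to give the 4-hydroxy-3,5-dimethoxybenzyl phenol F2. Ag2O in CH2Cl2 oxidizes this phenol to the p-quinone methide F3, whose C7 is captured at once by the C9' hydroxyl in a 5-exo oxa-Michael addition (the biomimetic closure) to give the furofuran with free ring A phenol F4. Allyl bromide and K2CO3 then restore the allyl ether and give 12.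

2. Step 13. The process at risk is stereocontrol in the magnesium enolate aldol of the hindered 2,6-dimethoxyphenoxyacetyl imide (low anti/syn or facial selectivity), together with retro-aldol cleavage during desilylation. The fallback sets out from 13 and comes back at 23. Phenol 13 is alkylated with the (S)-bromoacetyl imide 26 to give the ring B aryloxyacetyl imide of the (S)-auxiliary F5. A Bu2BOTf/Et3N syn-aldol with 19 gives the (2S,3R) syn adduct F6, in which the β centre is already correct and the α centre is epimeric. LiBH4 gives the threo (αR,βR) diol F7, and TBSCl with imidazole silylates the primary hydroxyl to give the γ-TBS ether F8. A Mitsunobu reaction with 4-nitrobenzoic acid (PPh3, DIAD) inverts the benzylic centre and gives the α-(4-nitrobenzoate) F9; K2CO3 in MeOH gives the erythro (αS,βR) alcohol F10; TBSOTf and 2,6-lutidine give 23.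

3. Step 11. The process at risk is acyl transfer: the hindered phenoxide may attack the exocyclic imide carbonyl of 16 instead of displacing bromide, which cleaves the auxiliary. The fallback sets out from 13 and comes back at 17, and builds the imide N–C bond last. Phenol 13 is alkylated with ethyl bromoacetate (K2CO3, acetone) to give the ethyl aryloxyacetate F11. LiOH in THF/water gives the aryloxyacetic acid F12. Pivaloyl chloride and Et3N give the mixed pivalic anhydride F13, which acylates the lithium salt of oxazolidinone 14 (n-BuLi, THF, −78 °C) to give 17.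

**Further compounds**

F1 | step 8 | monocyclic (7'R,8S,8'S)-tetrahydrofuran alcohol with 4-allyloxy-3,5-dimethoxybenzyl group on C8 | C=CCOc1c(OC)cc(cc1OC)C[C@@H]1CO[C@@H](c2cc(OC)c(O[Si](C(C)C)(C(C)C)C(C)C)c(OC)c2)[C@@H]1CO
F2 | step 8 | monocyclic tetrahydrofuran alcohol with 4-hydroxy-3,5-dimethoxybenzyl group on C8 | Oc1c(OC)cc(cc1OC)C[C@@H]1CO[C@@H](c2cc(OC)c(O[Si](C(C)C)(C(C)C)C(C)C)c(OC)c2)[C@@H]1CO
F3 | step 8 | p-quinone methide of F2 (C7 exocyclic alkene) | O=C1C(OC)=CC(=C[C@@H]2CO[C@@H](c3cc(OC)c(O[Si](C(C)C)(C(C)C)C(C)C)c(OC)c3)[C@@H]2CO)C=C1OC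
F4 | step 8 | furofuran with free ring A phenol and ring B TIPS ether | Oc1c(OC)cc(cc1OC)[C@@H]1OC[C@@H]2[C@H]1CO[C@H]2c1cc(OC)c(O[Si](C(C)C)(C(C)C)C(C)C)c(OC)c1
F5 | step 13 | ring B aryloxyacetyl imide of the (S)-auxiliary | C=CCOc1c(OC)cc(cc1OC)[C@@H]1OC[C@@H]2[C@H]1CO[C@H]2c1cc(OC)c(OCC(=O)N2[C@@H](Cc3ccccc3)COC2=O)c(OC)c1
F6 | step 13 | (2S,3R) syn-aldol adduct on ring B with (S)-auxiliary | C=CCOc1c(OC)cc(cc1OC)[C@@H]1OC[C@@H]2[C@H]1CO[C@H]2c1cc(OC)c(O[C@H](C(=O)N2[C@@H](Cc3ccccc3)COC2=O)[C@H](O)c2ccc(O[Si](C(C)C)(C(C)C)C(C)C)c(OC)c2)c(OC)c1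
F7 | step 13 | threo (αR,βR) diol on ring B | C=CCOc1c(OC)cc(cc1OC)[C@@H]1OC[C@@H]2[C@H]1CO[C@H]2c1cc(OC)c(O[C@H](CO)[C@H](O)c2ccc(O[Si](C(C)C)(C(C)C)C(C)C)c(OC)c2)c(OC)c1
F8 | step 13 | threo γ-TBS ether with free α-hydroxyl | C=CCOc1c(OC)cc(cc1OC)[C@@H]1OC[C@@H]2[C@H]1CO[C@H]2c1cc(OC)c(O[C@H](CO[Si](C)(C)C(C)(C)C)[C@H](O)c2ccc(O[Si](C(C)C)(C(C)C)C(C)C)c(OC)c2)c(OC)c1
F9 | step 13 | erythro α-(4-nitrobenzoate) γ-TBS ether (α centre inverted) | C=CCOc1c(OC)cc(cc1OC)[C@@H]1OC[C@@H]2[C@H]1CO[C@H]2c1cc(OC)c(O[C@H](CO[Si](C)(C)C(C)(C)C)[C@@H](OC(=O)c2ccc(cc2)[N+](=O)[O-])c2ccc(O[Si](C(C)C)(C(C)C)C(C)C)c(OC)c2)c(OC)c1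
F10 | step 13 | erythro (αS,βR) γ-TBS ether with free α-hydroxyl | C=CCOc1c(OC)cc(cc1OC)[C@@H]1OC[C@@H]2[C@H]1CO[C@H]2c1cc(OC)c(O[C@H](CO[Si](C)(C)C(C)(C)C)[C@@H](O)c2ccc(O[Si](C(C)C)(C(C)C)C(C)C)c(OC)c2)c(OC)c1
F11 | step 11 | ethyl (ring B aryloxy)acetate | C=CCOc1c(OC)cc(cc1OC)[C@@H]1OC[C@@H]2[C@H]1CO[C@H]2c1cc(OC)c(OCC(=O)OCC)c(OC)c1
F12 | step 11 | (ring B aryloxy)acetic acid | C=CCOc1c(OC)cc(cc1OC)[C@@H]1OC[C@@H]2[C@H]1CO[C@H]2c1cc(OC)c(OCC(O)=O)c(OC)c1
F13 | step 11 | mixed pivalic anhydride of F12 | C=CCOc1c(OC)cc(cc1OC)[C@@H]1OC[C@@H]2[C@H]1CO[C@H]2c1cc(OC)c(OCC(=O)OC(=O)C(C)(C)C)c(OC)c1
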